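**Retrosynthetic overview**
1. Endgame: the C15 acid is freed from its methyl ester and the C18 senecioate comes from a diol; the C12–C16 unit (C13 bought as a chiral half-ester) is joined to C11 of bicyclic aldehyde 22 by Wittig olefination, then hydrogenated.
2. Key disconnection: bonds C5–C10 and C8–C9 are made by one intramolecular Diels–Alder reaction of the open-chain trienal 21; rings A and B close together in step 13 and no ring of the skeleton exists before it.
3. Enabling feature: in ring B (C5–C6–C7–C8–C9–C10) the tertiary oxygen on C8 sits next to C9, whose substituent C11 is a plain CH2. With C6=C7 unsaturated, O-8 becomes the donor of a 1-silyloxy diene C5=C6–C7=C8 and C11, raised to formyl, makes C9=C10 an enal dienophile; C1–C3 and quaternary C4 of ring A are the four-atom tether from C5 to C10.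
4. Stereochemistry: C4 is set by catalysis (Sharpless epoxidation, then stereospecific epoxy silyl ether rearrangement); C5, C8, C9 and C10 are relayed from C4 and from three alkene geometries in the one event.
5. Triene assembly: Negishi carboalumination (precursor of C4), Julia–Kocienski olefination (C5=C6), carbocupration of ethyl but-2-ynoate (C9=C10) and soft enolisation (C7=C8).

Key step: step 13

Remark: labdane numbering is used for atoms (ring A C1–C5/C10, ring B C5–C10, side chain C11–C16, C17 on C8, C18 = CH2O and C19 = CH3 on C4, C20 on C10); the SMILES is read as (4S,5S,8S,9S,10R,13R), with the C18 oxygen equatorial and C19 axial, cis to C20.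

**Step 1**
Reactants: 1 5-chloropent-1-yne
Product: 4 (2E)-6-chloro-3-methylhex-2-en-1-ol, via alkenyldimethylalane 2 (not isolated), via lithium alkenylalanate 3 (not isolated)
Conditions: AlMe3, Cp2ZrCl2 (cat.), CH2Cl2, 0 °C to rt; n-BuLi, THF, −78 °C; (CH2O)n, −78 °C to rt; aq. HCl
Reagents that add atoms: trimethylaluminium C[Al](C)C; formaldehyde (as paraformaldehyde) C=O
Why: Negishi carboalumination (Cp2ZrCl2-catalysed syn addition of Me–Al, methyl to the internal carbon) followed by hydroxymethylation of the alanate with retention should give only the E alkene, whose geometry later decides the configuration at C4.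

**Step 2**
Reactants: 4 (2E)-6-chloro-3-methylhex-2-en-1-ol
Product: 5 [(2R,3R)-3-(3-chloropropyl)-3-methyloxiran-2-yl]methanol
Conditions: Ti(OiPr)4 (cat.), D-(−)-diisopropyl tartrate (cat.), tBuOOH, 4 Å molecular sieves, CH2Cl2, −20 °C
Reagents that add atoms: tert-butyl hydroperoxide CC(C)(C)OO
Why: Sharpless asymmetric epoxidation of an E-3,3-disubstituted allylic alcohol (geraniol type) with the D-(−)-tartrate is expected to give the (2R,3R)-epoxide, the stereocentre set by catalysis from which C4 is derived.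

**Step 3**
Reactants: 5 [(2R,3R)-3-(3-chloropropyl)-3-methyloxiran-2-yl]methanol
Product: 6 tert-butyl{[(2R,3R)-3-(3-chloropropyl)-3-methyloxiran-2-yl]methoxy}dimethylsilane
Conditions: TBSCl, imidazole, DMF, 0 °C to rt
Reagents that add atoms: tert-butyldimethylsilyl chloride CC(C)(C)[Si](C)(C)Cl
Why: Routine silylation of the primary alcohol installs the bulky siloxymethyl group that the rearrangement needs as migrating group and that later is the large substituent on C4.

**Step 4**
Reactants: 6 tert-butyl{[(2R,3R)-3-(3-chloropropyl)-3-methyloxiran-2-yl]methoxy}dimethylsilane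
Product: 7 (2R)-2-{[(tert-butyldimethylsilyl)oxy]methyl}-5-chloro-2-methylpentanal
Conditions: MeAl(OAr)2 (Ar = 4-bromo-2,6-di-tert-butylphenyl, 2 equiv), CH2Cl2, −78 °C
Reagents that add atoms: none
Why: Organoaluminium-promoted rearrangement of a 2,3-epoxy silyl ether (semipinacol-type 1,2-shift): the bulky Lewis acid ionises the tertiary C–O bond and the siloxymethyl group migrates anti to the leaving oxygen, so the epoxide chirality is transferred with inversion to the quaternary carbon (future C4).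

**Step 5**
Reactants: 8 2-(2-bromoethyl)-2-methyl-1,3-dioxolane; 9 1-phenyl-1H-tetrazole-5-thiol
Product: 10 5-{[2-(2-methyl-1,3-dioxolan-2-yl)ethyl]sulfanyl}-1-phenyl-1H-tetrazole
Conditions: K2CO3, acetone, rt
Reagents that add atoms: none
Why: SN2 S-alkylation of the acidic tetrazole thiol by the primary bromide under mild base leaves the ketal intact.

**Step 6**
Reactants: 10 5-{[2-(2-methyl-1,3-dioxolan-2-yl)ethyl]sulfanyl}-1-phenyl-1H-tetrazole
Product: 11 5-{[2-(2-methyl-1,3-dioxolan-2-yl)ethyl]sulfonyl}-1-phenyl-1H-tetrazole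
Conditions: H2O2 (30%), (NH4)6Mo7O24·4H2O (cat.), EtOH, 0 °C to rt
Reagents that add atoms: hydrogen peroxide OO
Why: Molybdate-catalysed peroxide oxidation of sulfide to sulfone is standard for Julia–Kocienski reagents and is compatible with the dioxolane.

**Step 7**
Reactants: 7 (2R)-2-{[(tert-butyldimethylsilyl)oxy]methyl}-5-chloro-2-methylpentanal; 11 5-{[2-(2-methyl-1,3-dioxolan-2-yl)ethyl]sulfonyl}-1-phenyl-1H-tetrazole
Product: 13 tert-butyl{[(2S,3E)-2-(3-chloropropyl)-2-methyl-5-(2-methyl-1,3-dioxolan-2-yl)pent-3-en-1-yl]oxy}dimethylsilane, via potassium sulfonyl carbanion 12 (not isolated)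
Conditions: KN(SiMe3)2, 1,2-dimethoxyethane, −60 °C; then 7, −60 °C to rt
Reagents that add atoms: none
Why: Julia–Kocienski olefination (addition, Smiles rearrangement, loss of SO2 and tetrazolone) of a 1-phenyltetrazolyl sulfone with an α-branched aldehyde is expected to give the E alkene C5=C6, and the aldehyde cannot epimerise because its α-carbon is quaternary.

**Step 8**
Reactants: 13 tert-butyl{[(2S,3E)-2-(3-chloropropyl)-2-methyl-5-(2-methyl-1,3-dioxolan-2-yl)pent-3-en-1-yl]oxy}dimethylsilane; 14 ethyl but-2-ynoate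
Product: 17 ethyl (2E,7S,8E)-7-{[(tert-butyldimethylsilyl)oxy]methyl}-3,7-dimethyl-10-(2-methyl-1,3-dioxolan-2-yl)deca-2,8-dienoate, via alkylmagnesium chloride 15 (not isolated), via alkylcopper reagent 16 (not isolated)
Conditions: Mg, THF, reflux; CuBr·SMe2 (1 equiv), −78 °C; then 14, −78 °C; MeOH quench at −78 °C
Reagents that add atoms: none
Why: Conjugate addition of an alkylcopper reagent to an ynoate (carbocupration) is a syn addition, so protonation of the alkenylcopper adduct at −78 °C should give the (2E)-3-methyl enoate with the new chain trans to the ester, which fixes the dienophile geometry that later relates C9 to C10.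

**Step 9**
Reactants: 17 ethyl (2E,7S,8E)-7-{[(tert-butyldimethylsilyl)oxy]methyl}-3,7-dimethyl-10-(2-methyl-1,3-dioxolan-2-yl)deca-2,8-dienoate
Product: 18 ethyl (2E,7S,8E)-7-{[(tert-butyldimethylsilyl)oxy]methyl}-3,7-dimethyl-11-oxododeca-2,8-dienoate
Conditions: pyridinium p-toluenesulfonate (cat.), acetone/H2O, 45 °C
Reagents that add atoms: water O
Why: Mild acid-catalysed acetal hydrolysis should release the β,γ-unsaturated methyl ketone without moving the C5=C6 double bond into conjugation and without cleaving the primary TBS ether.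

**Step 10**
Reactants: 18 ethyl (2E,7S,8E)-7-{[(tert-butyldimethylsilyl)oxy]methyl}-3,7-dimethyl-11-oxododeca-2,8-dienoate
Product: 19 ethyl (2E,7S,8E,10Z)-7-{[(tert-butyldimethylsilyl)oxy]methyl}-3,7-dimethyl-11-[(triethylsilyl)oxy]dodeca-2,8,10-trienoate
Conditions: Et3SiOTf, Et3N, Et2O, −78 to 0 °C
Reagents that add atoms: triethylsilyl trifluoromethanesulfonate CC[Si](CC)(CC)OS(=O)(=O)C(F)(F)F
Why: Soft enolisation (silyl triflate/tertiary amine) removes the doubly activated hydrogen between carbonyl and alkene rather than a methyl hydrogen, giving the conjugated silyl dienol ether, whose Z geometry (OSi cis to the vinyl group) is favoured because the E isomer would place the methyl cis to the vinyl group (allylic strain).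

**Step 11**
Reactants: 19 ethyl (2E,7S,8E,10Z)-7-{[(tert-butyldimethylsilyl)oxy]methyl}-3,7-dimethyl-11-[(triethylsilyl)oxy]dodeca-2,8,10-trienoate
Product: 20 (2E,7S,8E,10Z)-7-{[(tert-butyldimethylsilyl)oxy]methyl}-3,7-dimethyl-11-[(triethylsilyl)oxy]dodeca-2,8,10-trien-1-ol
Conditions: iBu2AlH, CH2Cl2, −78 °C; aq. NaOH work-up
Reagents that add atoms: none
Why: iBu2AlH reduces the conjugated ester in 1,2 fashion to the allylic alcohol at low temperature, while the silyl ether and silyl enol ether are inert to hydride and to the basic work-up.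

**Step 12**
Reactants: 20 (2E,7S,8E,10Z)-7-{[(tert-butyldimethylsilyl)oxy]methyl}-3,7-dimethyl-11-[(triethylsilyl)oxy]dodeca-2,8,10-trien-1-ol
Product: 21 (2E,7S,8E,10Z)-7-{[(tert-butyldimethylsilyl)oxy]methyl}-3,7-dimethyl-11-[(triethylsilyl)oxy]dodeca-2,8,10-trienal
Conditions: MnO2 (activated, excess), CH2Cl2, rt
Reagents that add atoms: none
Why: MnO2 oxidises allylic alcohols selectively to enals under neutral heterogeneous conditions without E/Z isomerisation, so the acid-labile dienol ether and the dienophile geometry should be preserved.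

**Step 13**
Reactants: 21 (2E,7S,8E,10Z)-7-{[(tert-butyldimethylsilyl)oxy]methyl}-3,7-dimethyl-11-[(triethylsilyl)oxy]dodeca-2,8,10-trienal
Product: 22 (1S,2S,4aS,5S,8aR)-5-{[(tert-butyldimethylsilyl)oxy]methyl}-2,5,8a-trimethyl-2-[(triethylsilyl)oxy]-1,2,4a,5,6,7,8,8a-octahydronaphthalene-1-carbaldehyde
Conditions: Me2AlCl (0.3 equiv), CH2Cl2 (0.01 M), −78 to −20 °C; Et3N/aq. NaHCO3 quench
Reagents that add atoms: none
Why: Lewis-acid-catalysed intramolecular Diels–Alder reaction (type 1, 1,3,9-decatriene to trans-octalin): Me2AlCl activates the enal, whose LUMO coefficient is largest at C10, and the 1-silyloxy diene has its largest HOMO coefficient at C5, so the concerted but asynchronous [4+2] forms C5–C10 ahead of C8–C9 in the electronically matched sense that the tether also imposes. The closest known reaction type is the Lewis-acid-promoted intramolecular Diels–Alder reaction of terminally activated decatrienals with 1-oxygenated dienes, and vinylketene acetals show that an oxygen in the inside position of a diene terminus is tolerated. Ring A closes as the six-membered ring spanned by the four-carbon tether C1–C4 through the C5–C10 bond, and ring B is the new cyclohexene closed suprafacially on both components through C5–C10 and C8–C9. C9 and C10 follow from the E dienophile (C11 and C20 cis), C8 from the Z enol ether (OSi inside, so O-8 ends up cis to H-5 and H-9 and C17 cis to C20), and the trans ring fusion from the endo transition state with the formyl group under the diene and the tether in a chair. The absolute sense of all four new centres is relayed from C4, because in that chair the larger CH2OTBS group should take the pseudo-equatorial site and the methyl the pseudo-axial site syn to the developing angular methyl. The step needs endo/chair over exo/boat selectivity, π-facial selectivity with respect to C4 and [4+2] over open-chain Mukaiyama-type addition, which low-temperature Lewis acid catalysis, the size difference of the two C4 substituents and the tether (no other ring size is accessible) are expected to secure.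

**Step 14**
Reactants: 23 (3R)-5-methoxy-3-methyl-5-oxopentanoic acid
Product: 24 methyl (3S)-4-iodo-3-methylbutanoate
Conditions: PhI(OAc)2, I2, 1,2-dichloroethane, hν (tungsten lamp), 80 °C
Reagents that add atoms: iodine II
Why: Hunsdiecker-type iododecarboxylation with a hypervalent iodine reagent (photolysis of the acyl hypoiodite, loss of CO2, iodine transfer to the primary radical) shortens the acid arm by one carbon, and the stereocentre is safe because it is β to the radical and not α to a carbonyl group.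

**Step 15**
Reactants: 24 methyl (3S)-4-iodo-3-methylbutanoate
Product: 25 [(2S)-4-methoxy-2-methyl-4-oxobutyl]triphenylphosphonium iodide
Conditions: PPh3, MeCN, reflux
Reagents that add atoms: triphenylphosphine c1ccc(cc1)P(c1ccccc1)c1ccccc1
Why: SN2 quaternisation of triphenylphosphine by the primary iodide gives the Wittig salt without touching the stereocentre.

**Step 16**
Reactants: 22 (1S,2S,4aS,5S,8aR)-5-{[(tert-butyldimethylsilyl)oxy]methyl}-2,5,8a-trimethyl-2-[(triethylsilyl)oxy]-1,2,4a,5,6,7,8,8a-octahydronaphthalene-1-carbaldehyde; 25 [(2S)-4-methoxy-2-methyl-4-oxobutyl]triphenylphosphonium iodide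
Product: 27 methyl (3S,4Z)-5-[(1S,2S,4aS,5S,8aR)-5-{[(tert-butyldimethylsilyl)oxy]methyl}-2,5,8a-trimethyl-2-[(triethylsilyl)oxy]-1,2,4a,5,6,7,8,8a-octahydronaphthalen-1-yl]-3-methylpent-4-enoate, via phosphonium ylide 26 (not isolated)
Conditions: NaN(SiMe3)2, THF, −78 to 0 °C; then 22, −78 °C to rt
Reagents that add atoms: none
Why: Wittig olefination with a non-stabilised ylide joins C11 to C12; the Z alkene is expected but its geometry is irrelevant because it is hydrogenated next, and neither C9 (addition to the aldehyde should outrun enolisation at −78 °C) nor C13 (not α to the ylide or the ester) should be affected.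

**Step 17**
Reactants: 27 methyl (3S,4Z)-5-[(1S,2S,4aS,5S,8aR)-5-{[(tert-butyldimethylsilyl)oxy]methyl}-2,5,8a-trimethyl-2-[(triethylsilyl)oxy]-1,2,4a,5,6,7,8,8a-octahydronaphthalen-1-yl]-3-methylpent-4-enoate
Product: 28 methyl (3R)-5-[(1S,2S,4aS,5S,8aR)-5-{[(tert-butyldimethylsilyl)oxy]methyl}-2,5,8a-trimethyl-2-[(triethylsilyl)oxy]decahydronaphthalen-1-yl]-3-methylpentanoate
Conditions: H2 (3 atm), PtO2 (cat.), EtOAc, rt
Reagents that add atoms: none
Why: Heterogeneous catalytic hydrogenation saturates both disubstituted alkenes (C6=C7 and C11=C12) without creating a stereocentre, and platinum is chosen over palladium to avoid hydrogenolysis of the allylic C8–O bond.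

**Step 18**
Reactants: 28 methyl (3R)-5-[(1S,2S,4aS,5S,8aR)-5-{[(tert-butyldimethylsilyl)oxy]methyl}-2,5,8a-trimethyl-2-[(triethylsilyl)oxy]decahydronaphthalen-1-yl]-3-methylpentanoate
Product: 29 methyl (3R)-5-[(1S,2S,4aS,5S,8aR)-2-hydroxy-5-(hydroxymethyl)-2,5,8a-trimethyldecahydronaphthalen-1-yl]-3-methylpentanoate
Conditions: HF·pyridine, pyridine/THF, 0 °C to rt
Reagents that add atoms: none
Why: Fluoride-mediated desilylation cleaves the primary TBS and the tertiary TES ether, the pyridine buffer keeps the tertiary alcohol from ionising and the methyl ester is untouched.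

**Step 19**
Reactants: 29 methyl (3R)-5-[(1S,2S,4aS,5S,8aR)-2-hydroxy-5-(hydroxymethyl)-2,5,8a-trimethyldecahydronaphthalen-1-yl]-3-methylpentanoate; 30 3-methylbut-2-enoyl chloride
Product: 31 methyl (3R)-5-[(1S,2S,4aS,5S,8aR)-2-hydroxy-2,5,8a-trimethyl-5-{[(3-methylbut-2-enoyl)oxy]methyl}decahydronaphthalen-1-yl]-3-methylpentanoate
Conditions: pyridine, DMAP (cat.), CH2Cl2, 0 °C
Reagents that add atoms: none
Why: DMAP-catalysed acylation is selective for the primary alcohol over the hindered tertiary C8 alcohol, and pyridine as a weak base avoids deconjugation of the senecioyl group via its vinylketene.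

**Step 20**
Reactants: 31 methyl (3R)-5-[(1S,2S,4aS,5S,8aR)-2-hydroxy-2,5,8a-trimethyl-5-{[(3-methylbut-2-enoyl)oxy]methyl}decahydronaphthalen-1-yl]-3-methylpentanoate
Product: 32 (3R)-5-[(1S,2S,4aS,5S,8aR)-2-hydroxy-2,5,8a-trimethyl-5-{[(3-methylbut-2-enoyl)oxy]methyl}decahydronaphthalen-1-yl]-3-methylpentanoic acid
Conditions: Me3SnOH, 1,2-dichloroethane, 70 °C; dilute aq. HCl work-up
Reagents that add atoms: trimethyltin hydroxide C[Sn](C)(C)O
Why: Me3SnOH-mediated hydrolysis is selective for the unhindered methyl ester, because the senecioate is a conjugated, β,β-disubstituted ester of a neopentyl-type alcohol and much less electrophilic, and the neutral conditions leave the tertiary alcohol and the trisubstituted alkene intact.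

**Compound list**
1 | 5-chloropent-1-yne | C#CCCCCl | starting material
2 | (E)-(5-chloro-2-methylpent-1-en-1-yl)dimethylalane | C[Al](C)/C=C(\C)CCCCl | intermediate
3 | lithium butyl[(E)-5-chloro-2-methylpent-1-en-1-yl]dimethylalanate | [Li+].CCCC[Al-](C)(C)/C=C(\C)CCCCl | intermediate
4 | (2E)-6-chloro-3-methylhex-2-en-1-ol | OC/C=C(\C)CCCCl | intermediate
5 | [(2R,3R)-3-(3-chloropropyl)-3-methyloxiran-2-yl]methanol | OC[C@H]1O[C@]1(C)CCCCl | intermediate
6 | tert-butyl{[(2R,3R)-3-(3-chloropropyl)-3-methyloxiran-2-yl]methoxy}dimethylsilane | CC(C)(C)[Si](C)(C)OC[C@H]1O[C@]1(C)CCCCl | intermediate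
7 | (2R)-2-{[(tert-butyldimethylsilyl)oxy]methyl}-5-chloro-2-methylpentanal | CC(C)(C)[Si](C)(C)OC[C@@](C=O)(C)CCCCl | intermediate
8 | 2-(2-bromoethyl)-2-methyl-1,3-dioxolane | CC1(CCBr)OCCO1 | starting material
9 | 1-phenyl-1H-tetrazole-5-thiol | Sc1nnnn1-c1ccccc1 | starting material
10 | 5-{[2-(2-methyl-1,3-dioxolan-2-yl)ethyl]sulfanyl}-1-phenyl-1H-tetrazole | CC1(CCSc2nnnn2-c2ccccc2)OCCO1 | intermediate
11 | 5-{[2-(2-methyl-1,3-dioxolan-2-yl)ethyl]sulfonyl}-1-phenyl-1H-tetrazole | CC1(CCS(=O)(=O)c2nnnn2-c2ccccc2)OCCO1 | intermediate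
12 | potassium 2-(2-methyl-1,3-dioxolan-2-yl)-1-[(1-phenyl-1H-tetrazol-5-yl)sulfonyl]ethan-1-ide | [K+].CC1(C[CH-]S(=O)(=O)c2nnnn2-c2ccccc2)OCCO1 | intermediate
13 | tert-butyl{[(2S,3E)-2-(3-chloropropyl)-2-methyl-5-(2-methyl-1,3-dioxolan-2-yl)pent-3-en-1-yl]oxy}dimethylsilane | CC(C)(C)[Si](C)(C)OC[C@@](/C=C/CC1(C)OCCO1)(C)CCCCl | intermediate
14 | ethyl but-2-ynoate | CCOC(=O)C#CC | starting material
15 | {(4S,5E)-4-{[(tert-butyldimethylsilyl)oxy]methyl}-4-methyl-7-(2-methyl-1,3-dioxolan-2-yl)hept-5-en-1-yl}magnesium chloride | CC(C)(C)[Si](C)(C)OC[C@@](/C=C/CC1(C)OCCO1)(C)CCC[Mg]Cl | intermediate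
16 | {(4S,5E)-4-{[(tert-butyldimethylsilyl)oxy]methyl}-4-methyl-7-(2-methyl-1,3-dioxolan-2-yl)hept-5-en-1-yl}copper | CC(C)(C)[Si](C)(C)OC[C@@](/C=C/CC1(C)OCCO1)(C)CCC[Cu] | intermediate
17 | ethyl (2E,7S,8E)-7-{[(tert-butyldimethylsilyl)oxy]methyl}-3,7-dimethyl-10-(2-methyl-1,3-dioxolan-2-yl)deca-2,8-dienoate | CCOC(=O)/C=C(\C)CCC[C@](C)(CO[Si](C)(C)C(C)(C)C)/C=C/CC1(C)OCCO1 | intermediate
18 | ethyl (2E,7S,8E)-7-{[(tert-butyldimethylsilyl)oxy]methyl}-3,7-dimethyl-11-oxododeca-2,8-dienoate | CCOC(=O)/C=C(\C)CCC[C@](C)(CO[Si](C)(C)C(C)(C)C)/C=C/CC(C)=O | intermediate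
19 | ethyl (2E,7S,8E,10Z)-7-{[(tert-butyldimethylsilyl)oxy]methyl}-3,7-dimethyl-11-[(triethylsilyl)oxy]dodeca-2,8,10-trienoate | CCOC(=O)/C=C(\C)CCC[C@](C)(CO[Si](C)(C)C(C)(C)C)/C=C/C=C(/C)O[Si](CC)(CC)CC | intermediate
20 | (2E,7S,8E,10Z)-7-{[(tert-butyldimethylsilyl)oxy]methyl}-3,7-dimethyl-11-[(triethylsilyl)oxy]dodeca-2,8,10-trien-1-ol | OC/C=C(\C)CCC[C@](C)(CO[Si](C)(C)C(C)(C)C)/C=C/C=C(/C)O[Si](CC)(CC)CC | intermediate
21 | (2E,7S,8E,10Z)-7-{[(tert-butyldimethylsilyl)oxy]methyl}-3,7-dimethyl-11-[(triethylsilyl)oxy]dodeca-2,8,10-trienal | O=C/C=C(\C)CCC[C@](C)(CO[Si](C)(C)C(C)(C)C)/C=C/C=C(/C)O[Si](CC)(CC)CC | intermediate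
22 | (1S,2S,4aS,5S,8aR)-5-{[(tert-butyldimethylsilyl)oxy]methyl}-2,5,8a-trimethyl-2-[(triethylsilyl)oxy]-1,2,4a,5,6,7,8,8a-octahydronaphthalene-1-carbaldehyde | CC(C)(C)[Si](C)(C)OC[C@@]1(C)CCC[C@]2(C)[C@@H]1C=C[C@](C)(O[Si](CC)(CC)CC)[C@H]2C=O | intermediate
23 | (3R)-5-methoxy-3-methyl-5-oxopentanoic acid (methyl hydrogen (R)-3-methylglutarate) | COC(=O)C[C@H](C)CC(=O)O | starting material
24 | methyl (3S)-4-iodo-3-methylbutanoate | COC(=O)C[C@H](C)CI | intermediate
25 | [(2S)-4-methoxy-2-methyl-4-oxobutyl]triphenylphosphonium iodide | COC(=O)C[C@H](C)C[P+](c1ccccc1)(c1ccccc1)c1ccccc1.[I-] | intermediate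
26 | methyl (3S)-3-methyl-4-(triphenyl-λ5-phosphanylidene)butanoate | COC(=O)C[C@H](C)C=P(c1ccccc1)(c1ccccc1)c1ccccc1 | intermediate
27 | methyl (3S,4Z)-5-[(1S,2S,4aS,5S,8aR)-5-{[(tert-butyldimethylsilyl)oxy]methyl}-2,5,8a-trimethyl-2-[(triethylsilyl)oxy]-1,2,4a,5,6,7,8,8a-octahydronaphthalen-1-yl]-3-methylpent-4-enoate | CC(C)(C)[Si](C)(C)OC[C@@]1(C)CCC[C@]2(C)[C@@H]1C=C[C@](C)(O[Si](CC)(CC)CC)[C@H]2/C=C\[C@@H](C)CC(=O)OC | intermediate
28 | methyl (3R)-5-[(1S,2S,4aS,5S,8aR)-5-{[(tert-butyldimethylsilyl)oxy]methyl}-2,5,8a-trimethyl-2-[(triethylsilyl)oxy]decahydronaphthalen-1-yl]-3-methylpentanoate | CC(C)(C)[Si](C)(C)OC[C@@]1(C)CCC[C@]2(C)[C@@H]1CC[C@](C)(O[Si](CC)(CC)CC)[C@H]2CC[C@@H](C)CC(=O)OC | intermediate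
29 | methyl (3R)-5-[(1S,2S,4aS,5S,8aR)-2-hydroxy-5-(hydroxymethyl)-2,5,8a-trimethyldecahydronaphthalen-1-yl]-3-methylpentanoate | OC[C@@]1(C)CCC[C@]2(C)[C@@H]1CC[C@](C)(O)[C@H]2CC[C@@H](C)CC(=O)OC | intermediate
30 | 3-methylbut-2-enoyl chloride (senecioyl chloride) | CC(C)=CC(Cl)=O | starting material
31 | methyl (3R)-5-[(1S,2S,4aS,5S,8aR)-2-hydroxy-2,5,8a-trimethyl-5-{[(3-methylbut-2-enoyl)oxy]methyl}decahydronaphthalen-1-yl]-3-methylpentanoate | CC(C)=CC(=O)OC[C@@]1(C)CCC[C@]2(C)[C@@H]1CC[C@](C)(O)[C@H]2CC[C@@H](C)CC(=O)OC | intermediate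
32 | (3R)-5-[(1S,2S,4aS,5S,8aR)-2-hydroxy-2,5,8a-trimethyl-5-{[(3-methylbut-2-enoyl)oxy]methyl}decahydronaphthalen-1-yl]-3-methylpentanoic acid | CC(C)=CC(=O)OC[C@@]1(C)CCC[C@]2(C)[C@@H]1CC[C@](C)(O)[C@H]2CC[C@@H](C)CC(=O)O | target

**Step count**
Total: 20 steps. Longest linear sequence: 16 steps (steps 1–4, 7–13, 16–20, from 5-chloropent-1-yne).

**Steps most likely to fail**

Step 13 (key step). Under the Lewis acid the cycloaddition may be diverted into ionic processes (protodesilylation of the dienol ether, open-chain vinylogous Mukaiyama–Michael addition), or the π-facial discrimination by C4 may be low. The fallback sets out from 19 and comes back at 22. The uncatalysed thermal intramolecular Diels–Alder reaction is run at the ester stage (toluene, BHT, 180 °C, sealed tube), where no Lewis acid is present and the adduct is robust enough for separation of C4 diastereomers; it should give ethyl (1S,2S,4aS,5S,8aR)-5-{[(tert-butyldimethylsilyl)oxy]methyl}-2,5,8a-trimethyl-2-[(triethylsilyl)oxy]-1,2,4a,5,6,7,8,8a-octahydronaphthalene-1-carboxylate F1. Reduction with LiAlH4 (Et2O, 0 °C) should give [(1R,2S,4aS,5S,8aR)-5-{[(tert-butyldimethylsilyl)oxy]methyl}-2,5,8a-trimethyl-2-[(triethylsilyl)oxy]-1,2,4a,5,6,7,8,8a-octahydronaphthalen-1-yl]methanol F2, and oxidation with Dess–Martin periodinane/NaHCO3 returns 22.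

Step 16. Addition of the bulky ylide to the aldehyde on C9, which is flanked by two fully substituted carbons, may be slow, so that base-induced β-elimination of triethylsilanol across C8–C9 competes. The fallback sets out from 24 and comes back at 28. Thiol 9 is alkylated with 24 (K2CO3, acetone) to give methyl (3S)-3-methyl-4-[(1-phenyl-1H-tetrazol-5-yl)sulfanyl]butanoate F3, which is oxidised (H2O2, (NH4)6Mo7O24·4H2O) to methyl (3S)-3-methyl-4-[(1-phenyl-1H-tetrazol-5-yl)sulfonyl]butanoate F4. Julia–Kocienski olefination of 22 with F4 under Barbier conditions (LiN(SiMe3)2 added to the mixture, THF, −78 °C), in which the smaller and more nucleophilic sulfonyl carbanion adds at low temperature, should give methyl (3S,4E)-5-[(1S,2S,4aS,5S,8aR)-5-{[(tert-butyldimethylsilyl)oxy]methyl}-2,5,8a-trimethyl-2-[(triethylsilyl)oxy]-1,2,4a,5,6,7,8,8a-octahydronaphthalen-1-yl]-3-methylpent-4-enoate F5. Hydrogenation under the conditions of step 17 gives 28.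

Step 20. The two carboxylic esters are told apart only by rate, so partial cleavage of the senecioate or incomplete conversion may result. The fallback sets out from 29 and comes back at 32. Saponification of 29 (LiOH, THF/H2O) gives (3R)-5-[(1S,2S,4aS,5S,8aR)-2-hydroxy-5-(hydroxymethyl)-2,5,8a-trimethyldecahydronaphthalen-1-yl]-3-methylpentanoic acid F6. Chemoselective alkylation of the carboxylate (Cs2CO3, allyl bromide, DMF) gives prop-2-en-1-yl (3R)-5-[(1S,2S,4aS,5S,8aR)-2-hydroxy-5-(hydroxymethyl)-2,5,8a-trimethyldecahydronaphthalen-1-yl]-3-methylpentanoate F7. Acylation with 30 as in step 19 gives prop-2-en-1-yl (3R)-5-[(1S,2S,4aS,5S,8aR)-2-hydroxy-2,5,8a-trimethyl-5-{[(3-methylbut-2-enoyl)oxy]methyl}decahydronaphthalen-1-yl]-3-methylpentanoate F8, and deallylation with Pd(PPh3)4 (cat.)/morpholine in THF gives 32 without any hydrolysis step in the presence of the senecioate.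

**Further compounds**
F1 | step 13 | ethyl (1S,2S,4aS,5S,8aR)-5-{[(tert-butyldimethylsilyl)oxy]methyl}-2,5,8a-trimethyl-2-[(triethylsilyl)oxy]-1,2,4a,5,6,7,8,8a-octahydronaphthalene-1-carboxylate | CC(C)(C)[Si](C)(C)OC[C@@]1(C)CCC[C@]2(C)[C@@H]1C=C[C@](C)(O[Si](CC)(CC)CC)[C@H]2C(=O)OCC
F2 | step 13 | [(1R,2S,4aS,5S,8aR)-5-{[(tert-butyldimethylsilyl)oxy]methyl}-2,5,8a-trimethyl-2-[(triethylsilyl)oxy]-1,2,4a,5,6,7,8,8a-octahydronaphthalen-1-yl]methanol | CC(C)(C)[Si](C)(C)OC[C@@]1(C)CCC[C@]2(C)[C@@H]1C=C[C@](C)(O[Si](CC)(CC)CC)[C@H]2CO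
F3 | step 16 | methyl (3S)-3-methyl-4-[(1-phenyl-1H-tetrazol-5-yl)sulfanyl]butanoate | COC(=O)C[C@H](C)CSc1nnnn1-c1ccccc1
F4 | step 16 | methyl (3S)-3-methyl-4-[(1-phenyl-1H-tetrazol-5-yl)sulfonyl]butanoate | COC(=O)C[C@H](C)CS(=O)(=O)c1nnnn1-c1ccccc1
F5 | step 16 | methyl (3S,4E)-5-[(1S,2S,4aS,5S,8aR)-5-{[(tert-butyldimethylsilyl)oxy]methyl}-2,5,8a-trimethyl-2-[(triethylsilyl)oxy]-1,2,4a,5,6,7,8,8a-octahydronaphthalen-1-yl]-3-methylpent-4-enoate | CC(C)(C)[Si](C)(C)OC[C@@]1(C)CCC[C@]2(C)[C@@H]1C=C[C@](C)(O[Si](CC)(CC)CC)[C@H]2/C=C/[C@@H](C)CC(=O)OC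
F6 | step 20 | (3R)-5-[(1S,2S,4aS,5S,8aR)-2-hydroxy-5-(hydroxymethyl)-2,5,8a-trimethyldecahydronaphthalen-1-yl]-3-methylpentanoic acid | OC[C@@]1(C)CCC[C@]2(C)[C@@H]1CC[C@](C)(O)[C@H]2CC[C@@H](C)CC(=O)O
F7 | step 20 | prop-2-en-1-yl (3R)-5-[(1S,2S,4aS,5S,8aR)-2-hydroxy-5-(hydroxymethyl)-2,5,8a-trimethyldecahydronaphthalen-1-yl]-3-methylpentanoate | OC[C@@]1(C)CCC[C@]2(C)[C@@H]1CC[C@](C)(O)[C@H]2CC[C@@H](C)CC(=O)OCC=C
F8 | step 20 | prop-2-en-1-yl (3R)-5-[(1S,2S,4aS,5S,8aR)-2-hydroxy-2,5,8a-trimethyl-5-{[(3-methylbut-2-enoyl)oxy]methyl}decahydronaphthalen-1-yl]-3-methylpentanoate | CC(C)=CC(=O)OC[C@@]1(C)CCC[C@]2(C)[C@@H]1CC[C@](C)(O)[C@H]2CC[C@@H](C)CC(=O)OCC=C
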